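Retrosynthesis: the C11 acetate, the C8 methacrylate, the C4=C5 enone and the C8 configuration are adjusted late; the cis-fused bicycle is then cut at C1–C5 and C9–C10 in one [5+2] retron.
Enabling feature: in the seven-membered ring the five-carbon run C5–C6–C7–C8–C9 maps onto a vinylcyclopropane (ring C7–C8–C9, vinyl C5=C6), C10–C1 onto the inner π bond of an allene whose outer carbon becomes the C14 methyl, and C2–C3–C4 of the five-membered ring is the three-atom tether.
Forward: a cyclopropane aldehyde (C6–C9, C11–C13) and an allenyl sulfone (C1–C5, C10, C14, C15) are made separately and joined at C5=C6 by Julia–Kocienski olefination; the rhodium-catalysed [5+2] cycloaddition then closes the five- and seven-membered rings together.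
Stereochemistry: C7/C8 of the cyclopropane come from a chiral dirhodium carboxylate; the cyclopropane relays this to C5 and C1 in the cycloaddition; the 8α-hydroxyl then directs hydrogen to C7 and C10; C8 is inverted by oxidation and hydride reduction anti to the C7 side chain.
Helpers: the 8α-oxygen (director), the PMB and silyl ethers, the C3 carbinol and the C4/C5 stereocentres (from methyl (R)-3-hydroxy-2-methylpropanoate and a catalyst-controlled propargylation) are all erased by the time the C3 ketone and the C4=C5 alkene are in place.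

Key step: step 15

Remark: guaiane numbering is used (C1/C5 ring fusion, C3 carbonyl, C15 methyl on C4, C11–C13 side chain on C7, ester on C8, C14 methyl on C10); β is the face of H1 in the target (also the face of the C8 ester, the C7 side chain and the C10 methyl), α the opposite face; the (R)-DOSP and (S)-TRIP catalyst enantiomers are assigned by analogy with model substrates.

Step 1
Reactants: 1 methyl 3-methylbut-3-enoate
Product: 2 methyl 2-diazo-3-methylbut-3-enoate
Conditions: 4-acetamidobenzenesulfonyl azide, DBU, MeCN, 0 °C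
Reagents that add atoms: 4-acetamidobenzenesulfonyl azide, CC(=O)Nc1ccc(cc1)S(=O)(=O)N=[N+]=[N-]
Why: Regitz diazo transfer onto the methylene that is both allylic and α to the ester gives the vinyldiazoacetate without moving the alkene; no stereocenter is formed and the product is used cold and fresh.

Step 2
Reactants: 3 4-methoxybenzyl alcohol
Product: 4 4-methoxybenzyl vinyl ether
Conditions: Pd(OCOCF3)2 (0.5 mol %), 4,7-diphenyl-1,10-phenanthroline, Et3N (cat.), butyl vinyl ether (solvent), 75 °C
Reagents that add atoms: butyl vinyl ether, C=COCCCC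
Why: Palladium-catalysed transfer vinylation (transetherification) of a primary benzylic alcohol is an equilibrium driven by the excess vinyl ether; no stereocenter.

Step 3
Reactants: 2 methyl 2-diazo-3-methylbut-3-enoate; 4 4-methoxybenzyl vinyl ether
Product: 5 methyl (1R,2S)-2-[(4-methoxybenzyl)oxy]-1-(prop-1-en-2-yl)cyclopropane-1-carboxylate (ether cis to the isopropenyl group)
Conditions: Rh2(R-DOSP)4 (1 mol %; DOSP = N-(4-dodecylphenylsulfonyl)prolinate), hexanes, −40 °C, slow addition of 2 to 4 (3 equiv)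
Reagents that add atoms: none
Why: Donor/acceptor dirhodium-carbenoid cyclopropanation of an electron-rich vinyl ether is concerted and places the alkene substituent cis to the donor (isopropenyl) and trans to the ester, while the R-configured prolinate catalyst selects the alkene face, which by analogy with styrene and alkyl vinyl ethers should give the (1R,2S) isomer; C7 and C8 are set here.

Step 4
Reactants: 5 methyl (1R,2S)-2-[(4-methoxybenzyl)oxy]-1-(prop-1-en-2-yl)cyclopropane-1-carboxylate
Product: 6 methyl (1S,2S)-2-[(4-methoxybenzyl)oxy]-1-(2-methyloxiran-2-yl)cyclopropane-1-carboxylate (both epimers at the oxirane carbon)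
Conditions: dimethyldioxirane, acetone, 0 °C
Reagents that add atoms: dimethyldioxirane, CC1(C)OO1
Why: Neutral oxygen transfer to the 1,1-disubstituted alkene (epoxidation) avoids the acid that would open the donor–acceptor cyclopropane; the oxirane centre forms as a mixture and is erased in step 5.

Step 5
Reactants: 6 methyl (1S,2S)-2-[(4-methoxybenzyl)oxy]-1-(2-methyloxiran-2-yl)cyclopropane-1-carboxylate
Product: 7 2-[(1S,2S)-1-(hydroxymethyl)-2-[(4-methoxybenzyl)oxy]cyclopropyl]propan-2-ol
Conditions: LiAlH4, THF, 0 °C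
Reagents that add atoms: none
Why: LiAlH4 reduces the ester to the primary alcohol and opens the 2,2-disubstituted epoxide by SN2 hydride attack at its CH2 terminus, which gives the tertiary carbinol C11 with both methyl groups and leaves the ring stereocenters untouched.

Step 6
Reactants: 7 2-[(1S,2S)-1-(hydroxymethyl)-2-[(4-methoxybenzyl)oxy]cyclopropyl]propan-2-ol
Product: 8 bis(triethylsilyl) ether of 7 (primary and tertiary oxygen both silylated)
Conditions: Et3SiOSO2CF3 (2.4 equiv), 2,6-lutidine, CH2Cl2, −78 to 0 °C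
Reagents that add atoms: triethylsilyl trifluoromethanesulfonate, CC[Si](CC)(CC)OS(=O)(=O)C(F)(F)F
Why: Silyl triflate/lutidine silylation covers the primary and the hindered tertiary hydroxyl, so that no ionisable tertiary cyclopropylcarbinol reaches the basic and Lewis acidic steps ahead.

Step 7
Reactants: 8 bis(triethylsilyl) ether of 7
Product: 9 (1S,2S)-2-[(4-methoxybenzyl)oxy]-1-[2-(triethylsilyloxy)propan-2-yl]cyclopropane-1-carbaldehyde
Conditions: (COCl)2, DMSO, CH2Cl2, −78 to −40 °C; then Et3N
Reagents that add atoms: none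
Why: Under Swern conditions a primary triethylsilyl ether is cleaved and oxidised directly to the aldehyde while tertiary silyl and benzyl-type ethers are inert, and the amine-only finish spares the sensitive alkoxycyclopropane aldehyde.

Step 8
Reactants: 10 methyl (R)-3-hydroxy-2-methylpropanoate
Product: 11 methyl (S)-2-methyl-3-[(1-phenyl-1H-tetrazol-5-yl)sulfanyl]propanoate
Conditions: 1-phenyl-1H-tetrazole-5-thiol, PPh3, DIAD, THF, 0 °C to rt
Reagents that add atoms: 1-phenyl-1H-tetrazole-5-thiol, Sc1nnnn1-c1ccccc1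
Why: Mitsunobu thioetherification of the primary alcohol with the acidic heteroaryl thiol; the C4 stereocenter of the starting ester is not involved.

Step 9
Reactants: 11 methyl (S)-2-methyl-3-[(1-phenyl-1H-tetrazol-5-yl)sulfanyl]propanoate
Product: 12 (S)-2-methyl-3-[(1-phenyl-1H-tetrazol-5-yl)sulfanyl]propanal
Conditions: i-Bu2AlH (1.1 equiv), CH2Cl2, −78 °C
Reagents that add atoms: none
Why: Partial ester reduction stops at the aluminium hemiacetal at −78 °C and releases the aldehyde on work-up; it is used at once to avoid epimerisation at C4 or β-elimination of the thiolate.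

Step 10
Reactants: 12 (S)-2-methyl-3-[(1-phenyl-1H-tetrazol-5-yl)sulfanyl]propanal
Product: 13 (2S,3S)-2-methyl-1-[(1-phenyl-1H-tetrazol-5-yl)sulfanyl]hex-5-yn-3-ol
Conditions: allenylboronic acid pinacol ester, (S)-TRIP phosphoric acid (5 mol %), 4 Å molecular sieves, toluene, 0 °C
Reagents that add atoms: allenylboronic acid pinacol ester, C=C=CB1OC(C)(C)C(C)(C)O1
Why: Chiral-phosphoric-acid-catalysed propargylation through a six-membered SE2' transition state is catalyst-controlled and should set C3 anti to the C4 methyl, against the small Felkin–Anh bias, so that both tether substituents later sit on the convex face.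

Step 11
Reactants: 13 (2S,3S)-2-methyl-1-[(1-phenyl-1H-tetrazol-5-yl)sulfanyl]hex-5-yn-3-ol
Product: 14 5-{[(2S,3S)-3-(tert-butyldimethylsilyloxy)-2-methylhex-5-yn-1-yl]sulfanyl}-1-phenyl-1H-tetrazole
Conditions: t-BuMe2SiCl, imidazole, DMF, rt
Reagents that add atoms: tert-butyldimethylsilyl chloride, CC(C)(C)[Si](C)(C)Cl
Why: Standard silylation of the secondary alcohol gives an ether that should survive base, rhodium, DDQ, hydrogenation and hydride and leave with fluoride together with the C11 silyl ether.

Step 12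
Reactants: 14 5-{[(2S,3S)-3-(tert-butyldimethylsilyloxy)-2-methylhex-5-yn-1-yl]sulfanyl}-1-phenyl-1H-tetrazole
Product: 16 5-{[(2S,3S)-3-(tert-butyldimethylsilyloxy)-2-methylhepta-5,6-dien-1-yl]sulfanyl}-1-phenyl-1H-tetrazole, via propargylic dicyclohexylamine 15 (not isolated)
Conditions: (CH2O)n, CuI (0.5 equiv), Cy2NH, 1,4-dioxane, reflux
Reagents that add atoms: paraformaldehyde (as formaldehyde), C=O
Why: Crabbé homologation, in which the copper-mediated Mannich reaction of the terminal alkyne gives the propargylic amine and a retro-imino-ene hydride shift then delivers the terminal allene and supplies C14.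

Step 13
Reactants: 16 5-{[(2S,3S)-3-(tert-butyldimethylsilyloxy)-2-methylhepta-5,6-dien-1-yl]sulfanyl}-1-phenyl-1H-tetrazole
Product: 17 5-{[(2S,3S)-3-(tert-butyldimethylsilyloxy)-2-methylhepta-5,6-dien-1-yl]sulfonyl}-1-phenyl-1H-tetrazole
Conditions: (NH4)6Mo7O24·4H2O (10 mol %), 30 % H2O2, EtOH, 0 °C to rt
Reagents that add atoms: hydrogen peroxide, OO
Why: Molybdate-catalysed peroxide oxidation of sulfide to sulfone should be selective for sulfur over the electron-poor terminal allene and the silyl ether.

Step 14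
Reactants: 17 5-{[(2S,3S)-3-(tert-butyldimethylsilyloxy)-2-methylhepta-5,6-dien-1-yl]sulfonyl}-1-phenyl-1H-tetrazole; 9 (1S,2S)-2-[(4-methoxybenzyl)oxy]-1-[2-(triethylsilyloxy)propan-2-yl]cyclopropane-1-carbaldehyde
Product: 18 (1S,2S)-1-[(1E,3R,4S)-4-(tert-butyldimethylsilyloxy)-3-methylocta-1,6,7-trien-1-yl]-2-[(4-methoxybenzyl)oxy]-1-[2-(triethylsilyloxy)propan-2-yl]cyclopropane
Conditions: KN(SiMe3)2, DME, −78 °C to rt
Reagents that add atoms: none
Why: Julia–Kocienski olefination of the non-enolisable α-quaternary aldehyde (addition, Smiles rearrangement, anti elimination) should give the E alkene C5=C6 that the cycloaddition needs, with no stereocenter touched.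

Step 15
Reactants: 18 (1S,2S)-1-[(1E,3R,4S)-4-(tert-butyldimethylsilyloxy)-3-methylocta-1,6,7-trien-1-yl]-2-[(4-methoxybenzyl)oxy]-1-[2-(triethylsilyloxy)propan-2-yl]cyclopropane
Product: 19 (1βH,4αH,5βH)-3β-(tert-butyldimethylsilyloxy)-8α-[(4-methoxybenzyl)oxy]-11-(triethylsilyloxy)guaia-6,10(14)-diene
Conditions: [Rh(CO)2Cl]2 (5 mol %), ClCH2CH2Cl (0.02 M), 80 °C
Reagents that add atoms: none
Why: Monovalent rhodium binds the C5=C6 alkene and cleaves the C7–C9 cyclopropane bond to a trivalent σ-alkyl/π-allyl rhodacycle (Rh–C9, allyl C5–C6–C7), the inner allene π bond C1=C10 inserts at the allyl terminus C5, and C(sp2)–C(sp3) reductive elimination joins C10 to C9, leaving C10=C14 exocyclic and C6=C7 in the ring. The closest known reaction type is the rhodium-catalysed intramolecular [5+2] cycloaddition of allene-tethered vinylcyclopropanes that carry substituents on the cyclopropane. The five-membered ring closes by migratory insertion in a 5-exo sense across the three-atom tether (bond C1–C5, cis ring fusion), and the seven-membered ring closes by reductive elimination from the eight-membered rhodacycle (bond C9–C10). C5 is controlled by the cyclopropane, because rhodium must sit on the face of C5=C6 toward which C9 points in the s-cis conformer that leads to the Z ring alkene, so the (7S,8S) cyclopropane should place H5 trans to the C8 ether; C1 follows from cis delivery across C1=C10 (H1 cis to H5), and C8 is carried through untouched. The step needs cleavage of C7–C9 and not C7–C8, secured because C7–C9 is the less substituted bond distal to the σ-withdrawing ether oxygen and gives a primary alkyl–rhodium, with the ether trans to the vinyl group and anti to Rh–C9 so that syn β-alkoxide elimination is geometrically disfavoured; it also needs reaction at the inner and not the terminal allene π bond, secured by the tether length, and the C3 silyl ether and C4 methyl both sit on the convex face so that the tether does not oppose the cyclopropane's facial demand.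

Step 16
Reactants: 19 (1βH,4αH,5βH)-3β-(tert-butyldimethylsilyloxy)-8α-[(4-methoxybenzyl)oxy]-11-(triethylsilyloxy)guaia-6,10(14)-diene
Product: 20 (1βH,4αH,5βH)-3β-(tert-butyldimethylsilyloxy)-11-(triethylsilyloxy)guaia-6,10(14)-dien-8α-ol
Conditions: DDQ (1.2 equiv), CH2Cl2/pH 7 buffer, 0 °C
Reagents that add atoms: none
Why: Oxidative cleavage of the 4-methoxybenzyl ether (hydride abstraction, hydrolysis of the oxocarbenium ion) frees only the 8α-hydroxyl and keeps both silyl ethers, so that a single directing group remains.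

Step 17
Reactants: 20 (1βH,4αH,5βH)-3β-(tert-butyldimethylsilyloxy)-11-(triethylsilyloxy)guaia-6,10(14)-dien-8α-ol
Product: 21 (1βH,4αH,5βH,7αH,10αH)-3β-(tert-butyldimethylsilyloxy)-11-(triethylsilyloxy)guaian-8α-ol
Conditions: [Ir(cod)(PCy3)(py)]PF6 (10 mol %), H2 (1–5 bar), CH2Cl2, rt
Reagents that add atoms: none
Why: Hydroxyl-directed homogeneous hydrogenation, in which iridium bound to the 8α-oxygen delivers hydrogen to the allylic C6=C7 and the homoallylic C10=C14 alkenes from the face of that oxygen, should set H7 and H10 α (side chain and C10 methyl β) against the concave shape of the cis-fused bicycle.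

Step 18
Reactants: 21 (1βH,4αH,5βH,7αH,10αH)-3β-(tert-butyldimethylsilyloxy)-11-(triethylsilyloxy)guaian-8α-ol
Product: 22 (1βH,4αH,5βH,7αH,10αH)-3β-(tert-butyldimethylsilyloxy)-11-(triethylsilyloxy)guaian-8-one
Conditions: Dess–Martin periodinane, pyridine, CH2Cl2, 0 °C to rt
Reagents that add atoms: none
Why: Dess–Martin oxidation under buffered, non-enolising conditions removes the temporary C8 stereocenter without epimerising C7 or eliminating the β-silyloxy group.

Step 19
Reactants: 22 (1βH,4αH,5βH,7αH,10αH)-3β-(tert-butyldimethylsilyloxy)-11-(triethylsilyloxy)guaian-8-one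
Product: 23 (1βH,4αH,5βH,7αH,10αH)-3β-(tert-butyldimethylsilyloxy)-11-(triethylsilyloxy)guaian-8β-ol
Conditions: LiBH(s-Bu)3, THF, −78 °C
Reagents that add atoms: none
Why: The bulky hydride should attack the cycloheptanone from the α face, anti to the β-oriented C7 side chain and C10 methyl (substrate-controlled reduction of a 2-substituted cycloalkanone), giving the 8β-alcohol cis to the side chain.

Step 20
Reactants: 23 (1βH,4αH,5βH,7αH,10αH)-3β-(tert-butyldimethylsilyloxy)-11-(triethylsilyloxy)guaian-8β-ol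
Product: 24 (1βH,4αH,5βH,7αH,10αH)-3β-(tert-butyldimethylsilyloxy)-11-(triethylsilyloxy)guaian-8β-yl methacrylate
Conditions: methacrylic anhydride, DMAP, Et3N, CH2Cl2, 0 to 40 °C
Reagents that add atoms: methacrylic anhydride, C=C(C)C(=O)OC(=O)C(C)=C
Why: DMAP-catalysed acylation of the only free hydroxyl installs the methacrylate with retention at C8.

Step 21
Reactants: 24 (1βH,4αH,5βH,7αH,10αH)-3β-(tert-butyldimethylsilyloxy)-11-(triethylsilyloxy)guaian-8β-yl methacrylate
Product: 25 (1βH,4αH,5βH,7αH,10αH)-3β,11-dihydroxyguaian-8β-yl methacrylate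
Conditions: HF·pyridine, THF/pyridine, 0 °C to rt
Reagents that add atoms: none
Why: Fluoride cleaves the secondary TBS and the tertiary TES ether under mildly acidic conditions that should neither hydrolyse nor migrate the methacrylate.

Step 22
Reactants: 25 (1βH,4αH,5βH,7αH,10αH)-3β,11-dihydroxyguaian-8β-yl methacrylate
Product: 26 (1βH,4αH,5βH,7αH,10αH)-11-hydroxy-3-oxoguaian-8β-yl methacrylate
Conditions: Dess–Martin periodinane, CH2Cl2, rt
Reagents that add atoms: none
Why: Dess–Martin oxidation converts the secondary C3 alcohol to the ketone, while the tertiary C11 alcohol cannot be oxidised and the acrylate is inert.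

Step 23
Reactants: 26 (1βH,4αH,5βH,7αH,10αH)-11-hydroxy-3-oxoguaian-8β-yl methacrylate
Product: 27 (1βH,4αH,5βH,7αH,10αH)-11-acetoxy-3-oxoguaian-8β-yl methacrylate
Conditions: Ac2O, Sc(OTf)3 (1 mol %), MeCN, −20 °C
Reagents that add atoms: acetic anhydride, CC(=O)OC(C)=O
Why: Lewis-acid-catalysed acetylation at low temperature acylates hindered tertiary alcohols faster than they ionise, so the C11 acetate should form without elimination.

Step 24
Reactants: 27 (1βH,4αH,5βH,7αH,10αH)-11-acetoxy-3-oxoguaian-8β-yl methacrylate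
Product: 28 (1βH,5βH,7αH,10αH)-11-acetoxy-3-(trimethylsilyloxy)guai-3-en-8β-yl methacrylate
Conditions: Me3SiCl, NaI, Et3N, MeCN, rt
Reagents that add atoms: chlorotrimethylsilane, C[Si](C)(C)Cl
Why: Me3SiI formed in the flask with Et3N equilibrates the silyl enol ethers (thermodynamic conditions), which should favour the tetrasubstituted C3=C4 isomer toward the methyl-bearing carbon.

Step 25
Reactants: 28 (1βH,5βH,7αH,10αH)-11-acetoxy-3-(trimethylsilyloxy)guai-3-en-8β-yl methacrylate
Product: 29 (1βH,7αH,10αH)-11-acetoxy-3-oxoguai-4-en-8β-yl methacrylate (CNP0318307.1)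
Conditions: Pd(OAc)2 (1.1 equiv), MeCN, rt
Reagents that add atoms: none
Why: Saegusa–Ito oxidation, in which divalent palladium adds to C4 of the enol ether from the convex β face and syn β-hydride elimination of the β-oriented H5 gives the C4=C5 enone, erases the helper stereocenters C4 and C5 and completes the target.

Compound list
1 | methyl 3-methylbut-3-enoate | C=C(C)CC(=O)OC | starting material
2 | methyl 2-diazo-3-methylbut-3-enoate | C=C(C)C(=[N+]=[N-])C(=O)OC | intermediate
3 | 4-methoxybenzyl alcohol | COc1ccc(CO)cc1 | starting material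
4 | 4-methoxybenzyl vinyl ether | C=COCc1ccc(OC)cc1 | intermediate
5 | methyl (1R,2S)-2-[(4-methoxybenzyl)oxy]-1-(prop-1-en-2-yl)cyclopropane-1-carboxylate | COC(=O)[C@@]1(C(C)=C)C[C@@H]1OCc1ccc(OC)cc1 | intermediate
6 | methyl (1S,2S)-2-[(4-methoxybenzyl)oxy]-1-(2-methyloxiran-2-yl)cyclopropane-1-carboxylate, both epimers at the oxirane carbon | COC(=O)[C@@]1(C2(C)CO2)C[C@@H]1OCc1ccc(OC)cc1 | intermediate
7 | 2-[(1S,2S)-1-(hydroxymethyl)-2-[(4-methoxybenzyl)oxy]cyclopropyl]propan-2-ol | OC[C@@]1(C(C)(C)O)C[C@@H]1OCc1ccc(OC)cc1 | intermediate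
8 | bis(triethylsilyl) ether of 7 | CC[Si](CC)(CC)OC[C@@]1(C(C)(C)O[Si](CC)(CC)CC)C[C@@H]1OCc1ccc(OC)cc1 | intermediate
9 | (1S,2S)-2-[(4-methoxybenzyl)oxy]-1-[2-(triethylsilyloxy)propan-2-yl]cyclopropane-1-carbaldehyde | O=C[C@@]1(C(C)(C)O[Si](CC)(CC)CC)C[C@@H]1OCc1ccc(OC)cc1 | intermediate
10 | methyl (R)-3-hydroxy-2-methylpropanoate | COC(=O)[C@H](C)CO | starting material
11 | methyl (S)-2-methyl-3-[(1-phenyl-1H-tetrazol-5-yl)sulfanyl]propanoate | COC(=O)[C@H](C)CSc1nnnn1-c1ccccc1 | intermediate
12 | (S)-2-methyl-3-[(1-phenyl-1H-tetrazol-5-yl)sulfanyl]propanal | O=C[C@H](C)CSc1nnnn1-c1ccccc1 | intermediate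
13 | (2S,3S)-2-methyl-1-[(1-phenyl-1H-tetrazol-5-yl)sulfanyl]hex-5-yn-3-ol | C#CC[C@H](O)[C@H](C)CSc1nnnn1-c1ccccc1 | intermediate
14 | 5-{[(2S,3S)-3-(tert-butyldimethylsilyloxy)-2-methylhex-5-yn-1-yl]sulfanyl}-1-phenyl-1H-tetrazole | C#CC[C@H](O[Si](C)(C)C(C)(C)C)[C@H](C)CSc1nnnn1-c1ccccc1 | intermediate
15 | propargylic dicyclohexylamine (Mannich base of 14, not isolated) | C1CCCCC1N(CC#CC[C@H](O[Si](C)(C)C(C)(C)C)[C@H](C)CSc1nnnn1-c1ccccc1)C1CCCCC1 | intermediate
16 | 5-{[(2S,3S)-3-(tert-butyldimethylsilyloxy)-2-methylhepta-5,6-dien-1-yl]sulfanyl}-1-phenyl-1H-tetrazole | C=C=CC[C@H](O[Si](C)(C)C(C)(C)C)[C@H](C)CSc1nnnn1-c1ccccc1 | intermediate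
17 | 5-{[(2S,3S)-3-(tert-butyldimethylsilyloxy)-2-methylhepta-5,6-dien-1-yl]sulfonyl}-1-phenyl-1H-tetrazole | C=C=CC[C@H](O[Si](C)(C)C(C)(C)C)[C@H](C)CS(=O)(=O)c1nnnn1-c1ccccc1 | intermediate
18 | (1S,2S)-1-[(1E,3R,4S)-4-(tert-butyldimethylsilyloxy)-3-methylocta-1,6,7-trien-1-yl]-2-[(4-methoxybenzyl)oxy]-1-[2-(triethylsilyloxy)propan-2-yl]cyclopropane | C=C=CC[C@H](O[Si](C)(C)C(C)(C)C)[C@H](C)/C=C/[C@@]1(C(C)(C)O[Si](CC)(CC)CC)C[C@@H]1OCc1ccc(OC)cc1 | intermediate
19 | (1βH,4αH,5βH)-3β-(tert-butyldimethylsilyloxy)-8α-[(4-methoxybenzyl)oxy]-11-(triethylsilyloxy)guaia-6,10(14)-diene | COc1ccc(cc1)CO[C@H]2CC(=C)[C@H]3C[C@H](O[Si](C)(C)C(C)(C)C)[C@H](C)[C@H]3C=C2C(C)(C)O[Si](CC)(CC)CC | intermediate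
20 | (1βH,4αH,5βH)-3β-(tert-butyldimethylsilyloxy)-11-(triethylsilyloxy)guaia-6,10(14)-dien-8α-ol | O[C@H]1CC(=C)[C@H]2C[C@H](O[Si](C)(C)C(C)(C)C)[C@H](C)[C@H]2C=C1C(C)(C)O[Si](CC)(CC)CC | intermediate
21 | (1βH,4αH,5βH,7αH,10αH)-3β-(tert-butyldimethylsilyloxy)-11-(triethylsilyloxy)guaian-8α-ol | O[C@H]1C[C@H](C)[C@H]2C[C@H](O[Si](C)(C)C(C)(C)C)[C@H](C)[C@H]2C[C@@H]1C(C)(C)O[Si](CC)(CC)CC | intermediate
22 | (1βH,4αH,5βH,7αH,10αH)-3β-(tert-butyldimethylsilyloxy)-11-(triethylsilyloxy)guaian-8-one | O=C1C[C@H](C)[C@H]2C[C@H](O[Si](C)(C)C(C)(C)C)[C@H](C)[C@H]2C[C@@H]1C(C)(C)O[Si](CC)(CC)CC | intermediate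
23 | (1βH,4αH,5βH,7αH,10αH)-3β-(tert-butyldimethylsilyloxy)-11-(triethylsilyloxy)guaian-8β-ol | O[C@@H]1C[C@H](C)[C@H]2C[C@H](O[Si](C)(C)C(C)(C)C)[C@H](C)[C@H]2C[C@@H]1C(C)(C)O[Si](CC)(CC)CC | intermediate
24 | (1βH,4αH,5βH,7αH,10αH)-3β-(tert-butyldimethylsilyloxy)-11-(triethylsilyloxy)guaian-8β-yl methacrylate | C=C(C)C(=O)O[C@@H]1C[C@H](C)[C@H]2C[C@H](O[Si](C)(C)C(C)(C)C)[C@H](C)[C@H]2C[C@@H]1C(C)(C)O[Si](CC)(CC)CC | intermediate
25 | (1βH,4αH,5βH,7αH,10αH)-3β,11-dihydroxyguaian-8β-yl methacrylate | C=C(C)C(=O)O[C@@H]1C[C@H](C)[C@H]2C[C@H](O)[C@H](C)[C@H]2C[C@@H]1C(C)(C)O | intermediate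
26 | (1βH,4αH,5βH,7αH,10αH)-11-hydroxy-3-oxoguaian-8β-yl methacrylate | C=C(C)C(=O)O[C@@H]1C[C@H](C)[C@H]2CC(=O)[C@H](C)[C@H]2C[C@@H]1C(C)(C)O | intermediate
27 | (1βH,4αH,5βH,7αH,10αH)-11-acetoxy-3-oxoguaian-8β-yl methacrylate | C=C(C)C(=O)O[C@@H]1C[C@H](C)[C@H]2CC(=O)[C@H](C)[C@H]2C[C@@H]1C(C)(C)OC(C)=O | intermediate
28 | (1βH,5βH,7αH,10αH)-11-acetoxy-3-(trimethylsilyloxy)guai-3-en-8β-yl methacrylate | C=C(C)C(=O)O[C@@H]1C[C@H](C)[C@H]2CC(O[Si](C)(C)C)=C(C)[C@H]2C[C@@H]1C(C)(C)OC(C)=O | intermediate
29 | (1βH,7αH,10αH)-11-acetoxy-3-oxoguai-4-en-8β-yl methacrylate, CNP0318307.1 | C=C(C)C(=O)O[C@@H]1C[C@H](C)[C@H]2CC(=O)C(C)=C2C[C@@H]1C(C)(C)OC(C)=O | target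

Total steps: 25. Longest linear sequence: 18 steps (steps 8–25 from 10; equally steps 1, 3–7 and 14–25 from 1).

Steps most likely to fail

Step 15. The allene insertion needs hours at 80 °C, during which the alkoxycyclopropane may open at the wrong bond or lose alkoxide from the rhodacycle, and the allene may oligomerise or isomerise. The fallback changes the π partner to an alkyne, which reacts at room temperature, and regenerates the exocyclic alkene afterwards. It sets out from 14 and 9. 14 is oxidised as in step 13 to the alkynyl sulfone F1. Julia–Kocienski olefination of F1 with 9 (KN(SiMe3)2, DME) gives the terminal alkyne vinylcyclopropane F2. Lithiation (n-BuLi, THF, −78 °C) and alkylation with Me3SiCH2OSO2CF3 gives the propargylsilane F3. The alkyne–vinylcyclopropane [5+2] cycloaddition with the cationic monovalent rhodium complex [Rh(cod)(C10H8)]SbF6 in ClCH2CH2Cl at rt should give the bicyclic allylsilane F4 (C1=C10, C10–CH2SiMe3, H5 β by the same cyclopropane relay). Protodesilylation in the SE2' sense (camphorsulfonic acid, CH2Cl2, −40 °C) should protonate C1 anti to the C5–C6 bond, hence cis to H5, and restore C10=C14; the route is rejoined at 19.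

Step 17. Delivery into the concave face may stall at the hindered trisubstituted C6=C7 alkene as the iridium catalyst deactivates, and the exocyclic alkene may migrate into the ring before it is reduced. The fallback splits the reduction into two separate directed events with different catalyst families. It sets out from 20. A short iridium run under the step 17 conditions is stopped once the 1,1-disubstituted alkene is consumed, giving the monoene F5 (C10 set, C6=C7 intact). F5 is then reduced with the cationic monovalent rhodium bisphosphine complex [Rh(nbd)(dppb)]BF4 under H2 (60 bar, THF), a hydroxyl-chelated dihydride pathway that tolerates hindered allylic alcohols and delivers from the same 8α face; the route is rejoined at 21.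

Step 24. Enol silane formation may give the less substituted C2=C3 regioisomer, which on oxidation would destroy C1, and the palladium step may eliminate toward the methyl group. The fallback controls the site through the acid-catalysed enol and uses a selenoxide elimination. It sets out from 27. PhSeCl in EtOAc at rt should selenenylate the more substituted C4 from the convex β face (the electron-poor methacrylate is not attacked), giving the α-phenylseleno ketone F6. Oxidation (H2O2, pyridine, CH2Cl2, 0 °C) and syn elimination of the selenoxide with the β-oriented H5 gives the C4=C5 enone directly; the route is rejoined at 29.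

Further compounds
F1 | step 15 | 5-{[(2S,3S)-3-(tert-butyldimethylsilyloxy)-2-methylhex-5-yn-1-yl]sulfonyl}-1-phenyl-1H-tetrazole | C#CC[C@H](O[Si](C)(C)C(C)(C)C)[C@H](C)CS(=O)(=O)c1nnnn1-c1ccccc1
F2 | step 15 | (1S,2S)-1-[(1E,3R,4S)-4-(tert-butyldimethylsilyloxy)-3-methylhept-1-en-6-yn-1-yl]-2-[(4-methoxybenzyl)oxy]-1-[2-(triethylsilyloxy)propan-2-yl]cyclopropane | C#CC[C@H](O[Si](C)(C)C(C)(C)C)[C@H](C)/C=C/[C@@]1(C(C)(C)O[Si](CC)(CC)CC)C[C@@H]1OCc1ccc(OC)cc1
F3 | step 15 | 8-(trimethylsilyl)oct-1-en-6-ynyl analogue of F2 (propargylsilane) | C[Si](C)(C)CC#CC[C@H](O[Si](C)(C)C(C)(C)C)[C@H](C)/C=C/[C@@]1(C(C)(C)O[Si](CC)(CC)CC)C[C@@H]1OCc1ccc(OC)cc1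
F4 | step 15 | (4αH,5βH)-3β-(tert-butyldimethylsilyloxy)-8α-[(4-methoxybenzyl)oxy]-11-(triethylsilyloxy)-14-(trimethylsilyl)guaia-1(10),6-diene | COc1ccc(cc1)CO[C@H]2CC(C[Si](C)(C)C)=C3C[C@H](O[Si](C)(C)C(C)(C)C)[C@H](C)[C@H]3C=C2C(C)(C)O[Si](CC)(CC)CC
F5 | step 17 | (1βH,4αH,5βH,10αH)-3β-(tert-butyldimethylsilyloxy)-11-(triethylsilyloxy)guai-6-en-8α-ol | O[C@H]1C[C@H](C)[C@H]2C[C@H](O[Si](C)(C)C(C)(C)C)[C@H](C)[C@H]2C=C1C(C)(C)O[Si](CC)(CC)CC
F6 | step 24 | (1βH,5βH,7αH,10αH)-11-acetoxy-3-oxo-4β-(phenylselanyl)guaian-8β-yl methacrylate | C=C(C)C(=O)O[C@@H]1C[C@H](C)[C@H]2CC(=O)[C@](C)([Se]c3ccccc3)[C@H]2C[C@@H]1C(C)(C)OC(C)=O
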